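**Plan**
- Retrosynthesis: cut the four ester C–O bonds and the lactone C12–O bond, then C7=C11; trace the epoxide back to a syn-4,5-diol; reconnect C14 (the C10 methyl) to C5 as a carbonyl bridge; cut C5–C6 and C9–C10.
- Enabling feature: C5 (oxygen) and C10 (methyl, C14) lie 1,6 across the ten-membered ring, so a C14 bridge makes the carbocycle the perimeter of a bicyclo[4.4.1]undecane, i.e. a tropone (C14, C10, C1–C5) plus a diene (C6–C9).
- Forward: 3-methyltropone and a 1-silyl-3-silyloxybutadiene give both seven-membered rings in one (6+4) step; the silyl enol ether then attaches C11–C13 at C7; singlet oxygen oxygenates C1/C4; Baeyer–Villiger cuts C5–C14; hydride and deoxygenation turn C14 into the methyl and release the ten-membered ring; epoxide, esters and butenolide come last.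
- C6 carries silicon as a masked hydroxyl: it cannot β-eliminate next to the C8 carbonyl and it steers the Baeyer–Villiger migration to C5.
- Stereochemistry: C5/C6/C10 from the exo cycloaddition (racemate, resolved at the first robust enone); C1/C4 from oxygen addition on the bridge face; C5–O and C6–O by retentive Baeyer–Villiger and Fleming–Tamao steps; the cis epoxide by double inversion; C8 by Luche reduction.

Key step: step 7

Remark: germacrane numbering is used for all ring compounds (C1–C10 ring, C11–C13 side chain on C7, C14 on C10, C15 on C4). "β" means the face of the ten-membered perimeter that carries the C14 bridge (later the C10 methyl). The target, (1S,4R,5S,6S,8S,10R), has 1β-OAc, 4β,5β-epoxide (4α-CH3), 6β-O, 8β-O and 10β-CH3.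

Step 1
Reactants: 1 3-methylanisole
Product: 2 1-methoxy-5-methylcyclohexa-1,4-diene
Conditions: Li, NH3 (l), t-BuOH, THF, −78 °C
Reagents that add atoms: none
Why: Birch reduction of a donor-substituted arene gives the 2,5-dihydro product with methoxy and methyl on the remaining double bonds.

Step 2
Reactants: 2 1-methoxy-5-methylcyclohexa-1,4-diene
Product: 4 3-methyltropone, via dibromocyclopropane adduct 3 (not isolated)
Conditions: CHBr3, KOt-Bu, pentane, −20 °C; then pyridine, 80 °C
Reagents that add atoms: bromoform, BrC(Br)Br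
Why: Dibromocarbene cyclopropanates the more electron-rich enol ether double bond; on heating, the adduct ionises with ring opening to a bromocycloheptadienone (loss of the O-methyl group) and eliminates HBr to the tropone, the classical dihalocarbene ring expansion of dihydroanisoles.

Step 3
Reactants: 5 but-3-yn-2-ol
Product: 6 (E)-4-[dimethyl(phenyl)silyl]but-3-en-2-ol
Conditions: PhMe2SiH, Pt2[(H2C=CHSiMe2)2O]3 (0.1 mol %), P(t-Bu)3, THF, rt
Reagents that add atoms: dimethylphenylsilane, C[SiH](C)c1ccccc1
Why: Platinum-catalysed syn hydrosilylation of the terminal alkyne with a bulky phosphine puts silicon on the terminal carbon and gives the E vinylsilane.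

Step 4
Reactants: 6 (E)-4-[dimethyl(phenyl)silyl]but-3-en-2-ol
Product: 7 (E)-4-[dimethyl(phenyl)silyl]but-3-en-2-one
Conditions: MnO2, CH2Cl2, rt
Reagents that add atoms: none
Why: MnO2 oxidises the allylic alcohol to the enone and leaves the vinylsilane untouched.

Step 5
Reactants: 7 (E)-4-[dimethyl(phenyl)silyl]but-3-en-2-one
Product: 8 (E)-3-(tert-butyldimethylsilyloxy)-1-[dimethyl(phenyl)silyl]buta-1,3-diene
Conditions: TBSOTf, Et3N, CH2Cl2, 0 °C
Reagents that add atoms: tert-butyldimethylsilyl triflate, CC(C)(C)[Si](C)(C)OS(=O)(=O)C(F)(F)F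
Why: Soft enolisation of the methyl ketone gives the 2-silyloxydiene with the E vinylsilane geometry intact.

Step 6
Reactants: 9 1,3-dihydroxyacetone dimer
Product: 10 1,3-bis(tert-butyldimethylsilyloxy)propan-2-one
Conditions: TBSCl, imidazole, DMF, rt
Reagents that add atoms: tert-butyldimethylsilyl chloride, CC(C)(C)[Si](C)(C)Cl
Why: The dimer dissociates in DMF and imidazole-promoted silylation caps both primary hydroxyls of the monomeric ketone.

Step 7
Reactants: 4 3-methyltropone; 8 (E)-3-(tert-butyldimethylsilyloxy)-1-[dimethyl(phenyl)silyl]buta-1,3-diene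
Product: 11 racemic 9-(tert-butyldimethylsilyloxy)-7-[dimethyl(phenyl)silyl]-5-methylbicyclo[4.4.1]undeca-2,4,8-trien-11-one (silyl group on the face of the carbonyl bridge)
Conditions: PhMe, 110 °C, sealed tube, BHT (cat.), 48–72 h
Reagents that add atoms: none
Why: A thermally allowed, concerted ten-electron [π6s + π4s] cycloaddition joins the tropone α-carbons (C5, C10) to the diene termini (C6, C9); it is the known exo-selective thermal (6+4) reaction of tropones with 1-substituted buta-1,3-dienes, applied here to a new pair. Two rings close in this one intermolecular annulation: the cycloheptene ring C14–C5–C6–C7–C8–C9–C10 and, as its consequence, the ten-membered perimeter C1–C10. C5 and C10 are bridgeheads and necessarily cis through C14; C6 is set by the E vinylsilane geometry together with the exo transition state (diene C7–C8 under the carbonyl, away from the triene), which puts silicon on the face of the C14 bridge. The step needs periselectivity ((6+4) over (4+2)), exo selectivity and one orientation: the first two are the normal thermal preference of tropone (endo secondary overlap is antibonding), and the orientation follows from the large HOMO coefficient at C9 (the CH2 terminus of the silyl enol ether) bonding to the unhindered tropone carbon C10 remote from the C4 methyl. The adduct is racemic and is resolved in step 9.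

Step 8
Reactants: 11 racemic cycloadduct; 10 1,3-bis(tert-butyldimethylsilyloxy)propan-2-one
Product: 13 racemic 8-[1,3-bis(tert-butyldimethylsilyloxy)propan-2-ylidene]-7-[dimethyl(phenyl)silyl]-5-methylbicyclo[4.4.1]undeca-2,4-diene-9,11-dione, via aldol adduct 12 (not isolated)
Conditions: TiCl4, CH2Cl2, −78 °C; then crude, Burgess reagent, PhMe, 50 °C
Reagents that add atoms: none
Why: Mukaiyama aldol addition of the regiodefined silyl enol ether carbon C7 to the TiCl4-activated α,α′-dioxygenated ketone forms C7–C11, and Burgess dehydration of the tertiary carbinol toward the acidic C7–H gives the conjugated enone; C11 carries two identical arms, so no alkene isomers or extra stereocentre arise.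

Step 9
Reactants: 13 racemic enone
Product: 14 enone as the single enantiomer drawn
Conditions: preparative HPLC, amylose tris(3,5-dimethylphenylcarbamate) on silica, hexane/i-PrOH
Reagents that add atoms: none
Why: Direct resolution on a polysaccharide chiral stationary phase at the first robust, UV-active intermediate; no stereocentre is formed, and the absolute configuration would be assigned by anomalous-dispersion crystallography of a later crystalline derivative.

Step 10
Reactants: 14 enone
Product: 15 1β,4β-epidioxy-2-ene (endoperoxide of 14)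
Conditions: O2, tetraphenylporphyrin (cat.), visible light, CH2Cl2, −20 °C
Reagents that add atoms: dioxygen (as singlet oxygen), O=O
Why: Singlet oxygen adds [4+2] to the s-cis cycloheptadiene from the face of the C14 bridge (the other face is screened by the C6–C9 bridge), which sets the C1 and C4 oxygens β and leaves the C4 methyl α; the electron-poor enone double bond does not compete.

Step 11
Reactants: 15 unsaturated endoperoxide
Product: 16 saturated 1β,4β-endoperoxide
Conditions: KO2CN=NCO2K, AcOH, CH2Cl2/MeOH, 0 °C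
Reagents that add atoms: none
Why: Diimide reduces the strained cis-disubstituted C2=C3 bond without cleaving the O–O bond or touching the tetrasubstituted enone.

Step 12
Reactants: 16 saturated endoperoxide
Product: 17 bridging lactone C5–O–C14(=O)–C10
Conditions: m-CPBA, NaHCO3, CH2Cl2, 0 °C → rt
Reagents that add atoms: m-chloroperbenzoic acid, OOC(=O)c1cccc(Cl)c1
Why: Silicon-directed Baeyer–Villiger oxidation: C5 carries the β-silyl donor whereas C10 adjoins the C9 methylene α to the C8 carbonyl, so C5 migrates with retention and C14 stays on C10; the conjugated C8 ketone and its electron-poor alkene react more slowly.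

Step 13
Reactants: 17 bridging lactone
Product: 18 6β-alcohol
Conditions: KBr, AcOOH, NaOAc, AcOH, rt
Reagents that add atoms: peracetic acid, CC(=O)OO
Why: Fleming–Tamao oxidation (bromodesilylation of the phenyl group, then peracid-induced 1,2-shift of C6 from silicon to oxygen) replaces silicon by hydroxyl with retention; the cis arrangement of C6–Si and C5–O disfavours anti elimination.

Step 14
Reactants: 18 6β-alcohol
Product: 19 6β-silyl ether
Conditions: TBSOTf, 2,6-lutidine, CH2Cl2, −78 → 0 °C
Reagents that add atoms: tert-butyldimethylsilyl triflate, CC(C)(C)[Si](C)(C)OS(=O)(=O)C(F)(F)F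
Why: Silyl triflate/lutidine silylation of the hindered secondary alcohol masks O6 so that it stays distinct from O4 and O5 after the reduction.

Step 15
Reactants: 19 6β-silyl ether
Product: 20 ten-membered 1β,4β,5β,8,14-pentaol (C8 epimers)
Conditions: LiAlH4, THF, 0 °C
Reagents that add atoms: none
Why: LiAlH4 opens the bridging lactone to the C14 primary and C5 secondary alcohols, cleaves the O–O bond to the 1,4-diol and reduces the enone carbonyl 1,2, which releases the ten-membered carbocycle; the C8 epimers are carried on together because C8 is reoxidised next.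

Step 16
Reactants: 20 pentaol
Product: 21 1β,4β,5β,14-tetrahydroxy-7(11)-en-8-one
Conditions: MnO2, CH2Cl2, rt
Reagents that add atoms: none
Why: MnO2 oxidises only the allylic C8 alcohol back to the enone, which merges the epimers and removes a γ-hydroxyl that could cyclise onto an activated C14.

Step 17
Reactants: 21 tetrahydroxy enone
Product: 22 1β,4β,5β-triol with the C10 methyl group
Conditions: PPh3, DEAD, 2-nitrobenzenesulfonylhydrazide, THF, −30 °C → rt
Reagents that add atoms: none
Why: Myers reductive deoxygenation: Mitsunobu displacement of the unhindered primary C14 hydroxyl by the sulfonylhydrazide, sulfinate loss and loss of N2 from the monoalkyl diazene give the methyl group, the secondary and tertiary hydroxyls reacting more slowly.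

Step 18
Reactants: 22 triol
Product: 25 4β,5β-epoxide (1β-ol), via cyclic orthoacetate 23 (not isolated), via chloro acetate 24 (not isolated)
Conditions: MeC(OMe)3, PPTS (cat.), CH2Cl2, rt; TMSCl, 0 °C; then K2CO3, MeOH, rt
Reagents that add atoms: none
Why: Kolb–Sharpless epoxide synthesis from the syn-4,5-diol: the orthoacetate is opened to an acetoxonium ion, chloride enters with inversion and the liberated alkoxide displaces it with a second inversion, so both C–O configurations are retained and the cis β-epoxide results (opening at either carbon converges).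

Step 19
Reactants: 25 epoxy alcohol
Product: 26 1β-acetate
Conditions: Ac2O, pyridine, DMAP (cat.), CH2Cl2, rt
Reagents that add atoms: acetic anhydride, CC(=O)OC(C)=O
Why: DMAP-catalysed acetylation of the only free hydroxyl.

Step 20
Reactants: 26 1β-acetate
Product: 27 8β-allylic alcohol
Conditions: NaBH4, CeCl3·7H2O, MeOH, −78 °C
Reagents that add atoms: none
Why: Luche 1,2-reduction of the enone; hydride should approach C8 from the α face, opposite the flanking β substituents at C6 (OTBS) and C10 (CH3), to give the 8β-alcohol.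

Step 21
Reactants: 27 8β-alcohol
Product: 28 8β-tiglate
Conditions: tigloyl chloride, pyridine, DMAP, CH2Cl2, 0 °C → rt
Reagents that add atoms: tigloyl chloride, C/C=C(\C)C(=O)Cl
Why: Nucleophile-catalysed acylation of the allylic alcohol; the E (tiglate) geometry is the stable one and is kept.

Step 22
Reactants: 28 8β-tiglate
Product: 29 6β,12,13-triol
Conditions: TBAF, AcOH, THF, 0 °C → rt
Reagents that add atoms: none
Why: Buffered fluoride cleaves the three silyl ethers; the buffer suppresses acyl migration, and the cis epoxy alcohol cannot undergo Payne rearrangement.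

Step 23
Reactants: 29 triol
Product: 30 13-oxo-12,6-olide
Conditions: TEMPO (cat.), PhI(OAc)2, CH2Cl2, rt
Reagents that add atoms: none
Why: TEMPO/PhI(OAc)2 oxidises both primary allylic alcohols to aldehydes; the one cis to O6 is trapped as the five-membered lactol and oxidised on to the butenolide (oxidative lactonisation of a (Z)-2-ene-1,4-diol), the other stays as the C13 aldehyde.

Step 24
Reactants: 30 13-oxo lactone
Product: 31 13-hydroxy-12,6-olide
Conditions: NaBH4, CeCl3·7H2O, MeOH, −78 °C
Reagents that add atoms: none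
Why: Luche conditions reduce the aldehyde 1,2 at low temperature and spare the lactone, the esters and the tetrasubstituted alkene.

Step 25
Reactants: 31 13-hydroxy lactone
Product: 32 CNP0287840.1
Conditions: Ac2O, pyridine, DMAP (cat.), CH2Cl2, 0 °C
Reagents that add atoms: acetic anhydride, CC(=O)OC(C)=O
Why: Acetylation of the primary allylic alcohol completes the target.

**Compound list**
1 | 3-methylanisole | COc1cccc(C)c1 | starting material
2 | 1-methoxy-5-methylcyclohexa-1,4-diene | COC1=CCC=C(C)C1 | intermediate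
3 | 7,7-dibromo-1-methoxy-3-methylbicyclo[4.1.0]hept-3-ene (racemic, cis-fused) | COC12CC(C)=CCC1C2(Br)Br | intermediate
4 | 3-methyltropone | CC1=CC(=O)C=CC=C1 | intermediate
5 | but-3-yn-2-ol (racemic) | CC(O)C#C | starting material
6 | (E)-4-[dimethyl(phenyl)silyl]but-3-en-2-ol (racemic) | CC(O)/C=C/[Si](C)(C)c1ccccc1 | intermediate
7 | (E)-4-[dimethyl(phenyl)silyl]but-3-en-2-one | CC(=O)/C=C/[Si](C)(C)c1ccccc1 | intermediate
8 | (E)-3-(tert-butyldimethylsilyloxy)-1-[dimethyl(phenyl)silyl]buta-1,3-diene | C=C(O[Si](C)(C)C(C)(C)C)/C=C/[Si](C)(C)c1ccccc1 | intermediate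
9 | 1,3-dihydroxyacetone dimer | OCC1(O)COC(O)(CO)CO1 | starting material
10 | 1,3-bis(tert-butyldimethylsilyloxy)propan-2-one | CC(C)(C)[Si](C)(C)OCC(=O)CO[Si](C)(C)C(C)(C)C | intermediate
11 | racemic exo cycloadduct: C14 ketone bridging C5/C10, C1=C2–C3=C4(CH3) diene, 6β-SiMe2Ph, C7=C8–OTBS (enantiomer shown is the one used later) | O=C1[C@H]2C=CC=C(C)[C@@H]1[C@@H]([Si](C)(C)c3ccccc3)C=C(O[Si](C)(C)C(C)(C)C)C2 | intermediate
12 | racemic aldol adduct: 8-ketone, C7 bearing C(OH)(CH2OTBS)2 anti to silicon | O=C1[C@H]2C=CC=C(C)[C@@H]1[C@@H]([Si](C)(C)c3ccccc3)[C@H](C(O)(CO[Si](C)(C)C(C)(C)C)CO[Si](C)(C)C(C)(C)C)C(=O)C2 | intermediate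
13 | racemic enone: 7(11)-en-8-one with two CH2OTBS on C11, 6β-SiMe2Ph, diene and C14 ketone bridge | O=C1[C@H]2C=CC=C(C)[C@@H]1[C@@H]([Si](C)(C)c3ccccc3)C(=C(CO[Si](C)(C)C(C)(C)C)CO[Si](C)(C)C(C)(C)C)C(=O)C2 | intermediate
14 | enone 13 as the single enantiomer drawn | O=C1[C@H]2C=CC=C(C)[C@@H]1[C@@H]([Si](C)(C)c3ccccc3)C(=C(CO[Si](C)(C)C(C)(C)C)CO[Si](C)(C)C(C)(C)C)C(=O)C2 | intermediate
15 | 1β,4β-epidioxy-2-ene (4α-methyl) | O=C1[C@H]2[C@@H]3C=C[C@@](C)(OO3)[C@@H]1[C@@H]([Si](C)(C)c4ccccc4)C(=C(CO[Si](C)(C)C(C)(C)C)CO[Si](C)(C)C(C)(C)C)C(=O)C2 | intermediate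
16 | saturated 1β,4β-endoperoxide | O=C1[C@H]2[C@@H]3CC[C@@](C)(OO3)[C@@H]1[C@@H]([Si](C)(C)c4ccccc4)C(=C(CO[Si](C)(C)C(C)(C)C)CO[Si](C)(C)C(C)(C)C)C(=O)C2 | intermediate
17 | bridging lactone C5β–O–C14(=O)–C10, 1β,4β-endoperoxide, 6β-SiMe2Ph, 7(11)-en-8-one | O=C1[C@H]2[C@@H]3CC[C@@](C)(OO3)[C@@H](O1)[C@@H]([Si](C)(C)c4ccccc4)C(=C(CO[Si](C)(C)C(C)(C)C)CO[Si](C)(C)C(C)(C)C)C(=O)C2 | intermediate
18 | 6β-alcohol of 17 | O=C1[C@H]2[C@@H]3CC[C@@](C)(OO3)[C@@H](O1)[C@@H](O)C(=C(CO[Si](C)(C)C(C)(C)C)CO[Si](C)(C)C(C)(C)C)C(=O)C2 | intermediate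
19 | 6β-OTBS ether of 18 | O=C1[C@H]2[C@@H]3CC[C@@](C)(OO3)[C@@H](O1)[C@@H](O[Si](C)(C)C(C)(C)C)C(=C(CO[Si](C)(C)C(C)(C)C)CO[Si](C)(C)C(C)(C)C)C(=O)C2 | intermediate
20 | 6β,12,13-tris(OTBS)germacr-7(11)-ene-1β,4β,5β,8,14-pentaol (both C8 epimers) | OC1C[C@@H](CO)[C@@H](O)CC[C@@](C)(O)[C@@H](O)[C@@H](O[Si](C)(C)C(C)(C)C)C1=C(CO[Si](C)(C)C(C)(C)C)CO[Si](C)(C)C(C)(C)C | intermediate
21 | 1β,4β,5β,14-tetrahydroxy-6β,12,13-tris(OTBS)germacr-7(11)-en-8-one | O=C1C[C@@H](CO)[C@@H](O)CC[C@@](C)(O)[C@@H](O)[C@@H](O[Si](C)(C)C(C)(C)C)C1=C(CO[Si](C)(C)C(C)(C)C)CO[Si](C)(C)C(C)(C)C | intermediate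
22 | 1β,4β,5β-trihydroxy-6β,12,13-tris(OTBS)germacr-7(11)-en-8-one (10β-methyl) | O=C1C[C@@H](C)[C@@H](O)CC[C@@](C)(O)[C@@H](O)[C@@H](O[Si](C)(C)C(C)(C)C)C1=C(CO[Si](C)(C)C(C)(C)C)CO[Si](C)(C)C(C)(C)C | intermediate
23 | 4β,5β-cyclic methyl orthoacetate of 22 (orthoester carbon as a mixture) | O=C1C[C@@H](C)[C@@H](O)CC[C@@]2(C)OC(C)(OC)O[C@H]2[C@@H](O[Si](C)(C)C(C)(C)C)C1=C(CO[Si](C)(C)C(C)(C)C)CO[Si](C)(C)C(C)(C)C | intermediate
24 | 4α-chloro-5β-acetoxy-1β-ol (4β-methyl) | O=C1C[C@@H](C)[C@@H](O)CC[C@](C)(Cl)[C@@H](OC(C)=O)[C@@H](O[Si](C)(C)C(C)(C)C)C1=C(CO[Si](C)(C)C(C)(C)C)CO[Si](C)(C)C(C)(C)C | intermediate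
25 | 4β,5β-epoxy-1β-hydroxy-6β,12,13-tris(OTBS)germacr-7(11)-en-8-one | O=C1C[C@@H](C)[C@@H](O)CC[C@@]2(C)O[C@H]2[C@@H](O[Si](C)(C)C(C)(C)C)C1=C(CO[Si](C)(C)C(C)(C)C)CO[Si](C)(C)C(C)(C)C | intermediate
26 | 1β-acetate of 25 | O=C1C[C@@H](C)[C@@H](OC(C)=O)CC[C@@]2(C)O[C@H]2[C@@H](O[Si](C)(C)C(C)(C)C)C1=C(CO[Si](C)(C)C(C)(C)C)CO[Si](C)(C)C(C)(C)C | intermediate
27 | 8β-alcohol | O[C@H]1C[C@@H](C)[C@@H](OC(C)=O)CC[C@@]2(C)O[C@H]2[C@@H](O[Si](C)(C)C(C)(C)C)C1=C(CO[Si](C)(C)C(C)(C)C)CO[Si](C)(C)C(C)(C)C | intermediate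
28 | 8β-tiglate | C/C=C(\C)C(=O)O[C@H]1C[C@@H](C)[C@@H](OC(C)=O)CC[C@@]2(C)O[C@H]2[C@@H](O[Si](C)(C)C(C)(C)C)C1=C(CO[Si](C)(C)C(C)(C)C)CO[Si](C)(C)C(C)(C)C | intermediate
29 | 1β-acetoxy-4β,5β-epoxy-8β-tigloyloxygermacr-7(11)-ene-6β,12,13-triol | C/C=C(\C)C(=O)O[C@H]1C[C@@H](C)[C@@H](OC(C)=O)CC[C@@]2(C)O[C@H]2[C@@H](O)C1=C(CO)CO | intermediate
30 | 1β-acetoxy-4β,5β-epoxy-13-oxo-8β-tigloyloxygermacr-7(11)-en-12,6-olide | C/C=C(\C)C(=O)O[C@H]1C[C@@H](C)[C@@H](OC(C)=O)CC[C@@]2(C)O[C@H]2[C@H]2OC(=O)C(C=O)=C12 | intermediate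
31 | 1β-acetoxy-4β,5β-epoxy-13-hydroxy-8β-tigloyloxygermacr-7(11)-en-12,6-olide | C/C=C(\C)C(=O)O[C@H]1C[C@@H](C)[C@@H](OC(C)=O)CC[C@@]2(C)O[C@H]2[C@H]2OC(=O)C(CO)=C12 | intermediate
32 | CNP0287840.1, (1S,4R,5S,6S,8S,10R)-1,13-diacetoxy-4,5-epoxy-8-tigloyloxygermacr-7(11)-en-12,6-olide | C/C=C(\C)C(=O)O[C@H]1C[C@@H](C)[C@@H](OC(C)=O)CC[C@@]2(C)O[C@H]2[C@H]2OC(=O)C(COC(C)=O)=C12 | target

**Count and risks**
Total: 25 steps. Longest linear sequence: 22 steps (5 → 32 through steps 3–5 and 7–25).

Steps most likely to fail: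

1. Step 7. The bulky silyl terminus may avoid the methyl-flanked α-carbon (loss of orientation), or (4+2) addition across the tropone may compete. Fallback, a stepwise anionic route from 7 and 4 back to 11: enone 7 is deprotonated at its methyl group with LiN(i-Pr)2 in THF at −78 °C to the cross-conjugated lithium dienolate F1. Its CH2 carbon (C9) adds 1,8 to the unhindered α-carbon of tropone 4 under charge control, giving the 7-substituted cycloheptatrienolate F2 with the orientation fixed by the first bond. On warming, F2 closes by intramolecular Michael addition of C5 onto the β-silyl enone (C6), and the resulting C8 enolate is silylated in the flask with TBSCl to give 11. The configuration at C6 would have to be confirmed, since a stepwise closure need not be exo.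

2. Step 12. Peracid addition to the shielded bridging carbonyl may be slow, so that migration of C10 or oxidation elsewhere competes. Fallback from 14, returning at 17: the Baeyer–Villiger step is moved ahead of the oxygenation, where C5 is both allylic and β-silyl. Bis(trimethylsilyl) peroxide with catalytic TMSOTf in CH2Cl2 at −40 °C, a ketone-selective oxidant that spares C=C bonds, converts 14 into the diene lactone F3. Singlet oxygen then adds to the diene of F3 on the bridge face to give the unsaturated endoperoxide lactone F4, and diimide reduction of its C2=C3 bond gives 17.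

3. Step 20. Facial selectivity of hydride addition to a conformationally mobile ten-membered enone may be poor or reversed. Fallback from 26, returning at 28: if the reduction gives mainly the 8α-alcohol F5, it is esterified with tiglic acid under Mitsunobu conditions (PPh3, diisopropyl azodicarboxylate, PhMe, 0 °C), which installs the tiglate with inversion at C8 and gives 28 directly, replacing step 21 for that material.

Further compounds
F1 | step 7 | lithium (E)-4-[dimethyl(phenyl)silyl]buta-1,3-dien-2-olate | [Li+].[O-]C(=C)/C=C/[Si](C)(C)c1ccccc1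
F2 | step 7 | lithium 7-{(E)-4-[dimethyl(phenyl)silyl]-2-oxobut-3-enyl}-3-methylcyclohepta-1,3,5-trien-1-olate (racemic) | [Li+].[O-]C1=CC(C)=CC=CC1CC(=O)/C=C/[Si](C)(C)c1ccccc1
F3 | step 12 | diene lactone: C5β–O–C14(=O)–C10 bridge, C1=C2–C3=C4(CH3) diene, 6β-SiMe2Ph, 7(11)-en-8-one | O=C1[C@H]2C=CC=C(C)[C@@H](O1)[C@@H]([Si](C)(C)c3ccccc3)C(=C(CO[Si](C)(C)C(C)(C)C)CO[Si](C)(C)C(C)(C)C)C(=O)C2
F4 | step 12 | unsaturated 1β,4β-endoperoxide of F3 | O=C1[C@H]2[C@@H]3C=C[C@@](C)(OO3)[C@@H](O1)[C@@H]([Si](C)(C)c4ccccc4)C(=C(CO[Si](C)(C)C(C)(C)C)CO[Si](C)(C)C(C)(C)C)C(=O)C2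
F5 | step 20 | 8α-alcohol (C8 epimer of 27) | O[C@@H]1C[C@@H](C)[C@@H](OC(C)=O)CC[C@@]2(C)O[C@H]2[C@@H](O[Si](C)(C)C(C)(C)C)C1=C(CO[Si](C)(C)C(C)(C)C)CO[Si](C)(C)C(C)(C)C
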